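**Retrosynthetic overview**

1. The target is (−)-epigallocatechin-(4β→6)-(−)-epigallocatechin 3-O-gallate. Its last C–C bond (upper C4 to lower C6) is made by capture of an upper flavan-4-yl cation by a per-O-benzylated lower unit whose C8 is blocked by bromine, so that only C6 is free and attack anti to the 3-oxygen gives 4β. One hydrogenolysis then removes fourteen benzyl groups and the bromine.
2. The lower unit is assembled from natural (−)-epigallocatechin: benzylation of the five phenols, esterification of O3 with 3,4,5-tris(benzyloxy)benzoic acid, bromination at C8.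
3. The cation precursor (a 4-ol) comes from a 4-methylidene flavan by C=C cleavage and reduction; the exocyclic CH2 is a temporary carbon that the route removes again.
4. Ring C of the upper unit is closed in one operation from two achiral pieces: 3,4,5-tris(benzyloxy)benzaldehyde (ring B, C2 and O1) and a 2-aryl-3-benzyloxyallyl boronate (C3, C4 and ring A with fluorine on C8a). A catalytic asymmetric alkoxyallylboration makes C2–C3 with both stereocentres, and the O1 alkoxide then displaces fluoride from C8a. Enabling feature: in ring C the unit O1–C2(aryl)–C3(O) is a syn-1,2-diol monoether (2,3-cis), which is what a γ-alkoxyallylboration of an aryl aldehyde delivers, and C8a of the phloroglucinol ring A is meta to both ring-A oxygens (on C5 and C7), so a fluorine there is inductively activated, is the only leaving group, and leaves the 5,7-dioxygenation intact.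
5. Ring order: rings A and B of the upper unit are bought as arenes (1,3,5-trifluorobenzene and the aldehyde), upper ring C is built in step 5, and all rings of the lower unit come from (−)-epigallocatechin and the gallic acid derivative.

Key step: step 5

Assumption (remark on the chemistry): hydride reduction in step 7 is taken to give mainly the all-cis 4-ol drawn as 13; its C4 epimer would serve equally, because C4 is ionised in step 11.

**Route**

Step 1
Reactants: 1 1,3,5-trifluorobenzene
Product: 2 1,3-bis(benzyloxy)-5-fluorobenzene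
Conditions: BnOH (2.05 equiv), NaH, NMP, 0 °C to 80 °C
Reagents that add atoms: benzyl alcohol, OCc1ccccc1
Why: Two successive nucleophilic aromatic substitutions of fluoride by sodium benzyloxide should stop at the diether, because only two equivalents of alkoxide are supplied and each alkoxy group lowers the electrophilicity of the ring.

Step 2
Reactants: 3 2-bromo-3,3-diethoxyprop-1-ene (2-bromoacrolein diethyl acetal)
Product: 4 2-bromo-3,3-bis(benzyloxy)prop-1-ene
Conditions: BnOH (2.5 equiv), pyridinium p-toluenesulfonate (cat.), toluene, 60 °C, reduced pressure (removal of EtOH)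
Reagents that add atoms: benzyl alcohol, OCc1ccccc1
Why: Acid-catalysed transacetalisation is driven to the dibenzyl acetal by removal of ethanol and installs the benzyl group that becomes the hydrogenolysable protecting group on O3.

Step 3
Reactants: 2 1,3-bis(benzyloxy)-5-fluorobenzene; 4 2-bromo-3,3-bis(benzyloxy)prop-1-ene
Product: 7 1,5-bis(benzyloxy)-2-[3,3-bis(benzyloxy)prop-1-en-2-yl]-3-fluorobenzene, via aryllithium 5 (not isolated), via arylzinc chloride 6 (not isolated)
Conditions: n-BuLi, THF, −78 °C; ZnCl2, −78 °C to rt; then 4, Pd(OAc)2 (3 mol%), 2-dicyclohexylphosphino-2',6'-dimethoxybiphenyl, THF, 50 °C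
Reagents that add atoms: none
Why: Fluorine and benzyloxy together direct ortho-lithiation at −78 °C to the carbon between them (the future C4a), transmetalation to zinc suppresses aryne formation, and a Negishi coupling with the alkenyl bromide forms the C4–C4a bond.

Step 4
Reactants: 7 1,5-bis(benzyloxy)-2-[3,3-bis(benzyloxy)prop-1-en-2-yl]-3-fluorobenzene
Product: 8 2-[(E)-3-(benzyloxy)-2-[2,4-bis(benzyloxy)-6-fluorophenyl]prop-2-en-1-yl]-4,4,5,5-tetramethyl-1,3,2-dioxaborolane (benzyloxy cis to CH2B)
Conditions: B2pin2 (1.2 equiv), CuCl (5 mol%), 4,5-bis(diphenylphosphino)-9,9-dimethylxanthene (5 mol%), KOtBu (10 mol%), THF, 30 °C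
Reagents that add atoms: bis(pinacolato)diboron, CC1(C)OB(OC1(C)C)B1OC(C)(C)C(C)(C)O1
Why: Copper-catalysed boryl substitution of an allyl acetal (borylcupration with boron on the terminal CH2, then β-alkoxide elimination) gives the γ-alkoxyallylboronate, and the surviving benzyloxy group should end up trans to the bulky di-ortho-substituted aryl group, that is cis to CH2B.

Step 5
Reactants: 8 the γ-benzyloxyallyl boronate; 9 3,4,5-tris(benzyloxy)benzaldehyde
Product: 11 (2R,3R)-3,5,7-tris(benzyloxy)-4-methylidene-2-[3,4,5-tris(benzyloxy)phenyl]chromane, via pinacol borate ester 10 (not isolated)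
Conditions: (S)-3,3'-bis(2,4,6-triisopropylphenyl)-1,1'-binaphthyl-2,2'-diyl hydrogen phosphate (5 mol%), 4 Å MS, toluene, −30 °C; then KOtBu (1.5 equiv), 18-crown-6, THF, 0 °C to 45 °C
Reagents that add atoms: none
Why: The chiral phosphoric acid activates the boronate so that C3 of 8 adds to the Si face of aldehyde 9 through a closed chair transition state (catalytic asymmetric alkoxyallylboration of aldehydes is the closest known reaction type), giving borate 10 with the C2–C3 bond in place; the (S)-catalyst is the enantiomer expected to expose that face. Because the benzyloxy group of 8 is cis to CH2B it sits axial in the chair while the aldehyde aryl group sits equatorial, which sets the syn (later 2,3-cis) relationship, and the catalyst sets the absolute sense (2R,3R). KOtBu then frees the secondary alkoxide O1, which closes the six-membered ring C by intramolecular nucleophilic aromatic substitution at C8a (addition–elimination through a Meisenheimer intermediate, the closure mode known for flavan pyran rings from 3,5-dialkoxyfluoroarenes). The step needs enantioface control, syn over anti, and O-arylation faster than base-induced migration of the exocyclic alkene; the first two rest on the catalyst and the alkene geometry of 8, the third on the single fluorine at C8a being activated by two meta benzyloxy groups and held next to O1 by the C4 tether. Neither new stereocentre is epimerisable here, because C4 is an alkene carbon and not a ketone.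

Step 6
Reactants: 11 the 4-methylidene flavan
Product: 12 (2R,3S)-3,5,7-tris(benzyloxy)-2-[3,4,5-tris(benzyloxy)phenyl]chroman-4-one (2,3-cis)
Conditions: OsO4 (2 mol%), NaIO4 (4 equiv), 2,6-lutidine, dioxane/H2O, rt
Reagents that add atoms: osmium tetroxide, O=[Os](=O)(=O)=O (catalytic oxygen donor); sodium periodate, [Na+].[O-]I(=O)(=O)=O (stoichiometric oxidant that restores it)
Why: Lemieux–Johnson oxidation (osmylation of the 1,1-disubstituted alkene, periodate cleavage of the diol) removes the temporary carbon under near-neutral conditions that should not epimerise C3, and OsO4 leaves the electron-rich arenes alone.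

Step 7
Reactants: 12 the 2,3-cis chroman-4-one
Product: 13 (2R,3R,4R)-3,5,7-tris(benzyloxy)-2-[3,4,5-tris(benzyloxy)phenyl]chroman-4-ol (all-cis)
Conditions: NaBH4, THF/MeOH, −20 °C
Reagents that add atoms: none
Why: Borohydride reduction of the aryl ketone, expected from the face anti to the axial 3-benzyloxy group, gives the benzylic 4-ol that serves as the cation precursor.

Step 8
Reactants: 14 (−)-epigallocatechin
Product: 15 (2R,3R)-5,7-bis(benzyloxy)-2-[3,4,5-tris(benzyloxy)phenyl]chroman-3-ol (penta-O-benzyl epigallocatechin)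
Conditions: BnBr (5.5 equiv), K2CO3, DMF, 0 °C to rt, argon
Reagents that add atoms: benzyl bromide, BrCc1ccccc1
Why: Williamson etherification under mild carbonate conditions should alkylate the five phenols and leave the much less acidic secondary 3-hydroxyl free and the C2 and C3 stereocentres untouched.

Step 9
Reactants: 15 penta-O-benzyl epigallocatechin; 16 3,4,5-tris(benzyloxy)benzoic acid
Product: 17 (2R,3R)-5,7-bis(benzyloxy)-2-[3,4,5-tris(benzyloxy)phenyl]chroman-3-yl 3,4,5-tris(benzyloxy)benzoate (octa-O-benzyl epigallocatechin gallate)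
Conditions: DCC (1.5 equiv), DMAP (0.3 equiv), CH2Cl2, 0 °C to rt
Reagents that add atoms: none
Why: Steglich esterification acylates the only free hydroxyl group (the axial 3-OH) through the acylpyridinium intermediate, with retention at C3 because the C3–O bond is not broken.

Step 10
Reactants: 17 octa-O-benzyl epigallocatechin gallate
Product: 18 (2R,3R)-5,7-bis(benzyloxy)-8-bromo-2-[3,4,5-tris(benzyloxy)phenyl]chroman-3-yl 3,4,5-tris(benzyloxy)benzoate
Conditions: NBS (1.0 equiv), CH2Cl2, −78 °C to −20 °C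
Reagents that add atoms: N-bromosuccinimide, O=C1CCC(=O)N1Br
Why: Electrophilic aromatic bromination takes place on the most electron-rich ring A at C8, the position that reacts first in 5,7-di-O-benzyl flavans, which blocks C8 and leaves C6 as the only nucleophilic site.

Step 11
Reactants: 13 the upper 4-ol; 18 the 8-bromo lower unit (3 equiv, excess recovered)
Product: 19 tetradeca-O-benzyl 8-bromo-epigallocatechin-(4β→6)-epigallocatechin 3-O-gallate (bromine on C8 of the lower unit; new C4–C6 bond trans to the 3-benzyloxy group)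
Conditions: TMSOTf (0.3 equiv), 4 Å MS, CH2Cl2, −78 °C to −40 °C; Et3N quench
Reagents that add atoms: none
Why: Lewis-acid ionisation of the 4-ol with loss of water gives the flavan-4-yl cation stabilised by O1 and the 5- and 7-oxygens, which C6 of 18 captures in a Friedel–Crafts reaction from the face anti to the 3-benzyloxy group (3,4-trans, 4β), C8 of 18 being blocked by bromine.

Step 12
Reactants: 19 the protected 8-bromo dimer
Product: 20 (−)-epigallocatechin-(4β→6)-(−)-epigallocatechin 3-O-gallate (upper unit 2R,3R,4S; lower unit 2R,3R), the target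
Conditions: H2 (1 atm), Pd(OH)2/C, Et3N (1.2 equiv), THF/MeOH/H2O, rt
Reagents that add atoms: none
Why: Hydrogenolysis over Pd(OH)2/C should cleave all fourteen benzyl ethers and the aryl C–Br bond in one operation without touching the stereocentres, the interflavan bond or the gallate ester.

**Compound list**

1 | 1,3,5-trifluorobenzene | Fc1cc(F)cc(F)c1 | starting material
2 | 1,3-bis(benzyloxy)-5-fluorobenzene | Fc1cc(OCc2ccccc2)cc(OCc2ccccc2)c1 | intermediate
3 | 2-bromo-3,3-diethoxyprop-1-ene | C=C(Br)C(OCC)OCC | starting material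
4 | 2-bromo-3,3-bis(benzyloxy)prop-1-ene | C=C(Br)C(OCc1ccccc1)OCc1ccccc1 | intermediate
5 | [2,4-bis(benzyloxy)-6-fluorophenyl]lithium (not isolated) | [Li]c1c(F)cc(OCc2ccccc2)cc1OCc1ccccc1 | intermediate
6 | [2,4-bis(benzyloxy)-6-fluorophenyl]zinc chloride (not isolated) | Cl[Zn]c1c(F)cc(OCc2ccccc2)cc1OCc1ccccc1 | intermediate
7 | 1,5-bis(benzyloxy)-2-[3,3-bis(benzyloxy)prop-1-en-2-yl]-3-fluorobenzene | C=C(c1c(F)cc(OCc2ccccc2)cc1OCc1ccccc1)C(OCc1ccccc1)OCc1ccccc1 | intermediate
8 | 2-[(E)-3-(benzyloxy)-2-[2,4-bis(benzyloxy)-6-fluorophenyl]prop-2-en-1-yl]-4,4,5,5-tetramethyl-1,3,2-dioxaborolane | CC1(C)OB(C/C(=C\OCc2ccccc2)c2c(F)cc(OCc3ccccc3)cc2OCc2ccccc2)OC1(C)C | intermediate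
9 | 3,4,5-tris(benzyloxy)benzaldehyde | O=Cc1cc(OCc2ccccc2)c(OCc2ccccc2)c(OCc2ccccc2)c1 | starting material
10 | 2-{[(1R,2R)-2-(benzyloxy)-3-[2,4-bis(benzyloxy)-6-fluorophenyl]-1-[3,4,5-tris(benzyloxy)phenyl]but-3-en-1-yl]oxy}-4,4,5,5-tetramethyl-1,3,2-dioxaborolane (not isolated) | C=C(c1c(F)cc(OCc2ccccc2)cc1OCc1ccccc1)[C@@H](OCc1ccccc1)[C@H](OB1OC(C)(C)C(C)(C)O1)c1cc(OCc2ccccc2)c(OCc2ccccc2)c(OCc2ccccc2)c1 | intermediate
11 | (2R,3R)-3,5,7-tris(benzyloxy)-4-methylidene-2-[3,4,5-tris(benzyloxy)phenyl]chromane | C=C1c2c(OCc3ccccc3)cc(OCc3ccccc3)cc2O[C@H](c2cc(OCc3ccccc3)c(OCc3ccccc3)c(OCc3ccccc3)c2)[C@@H]1OCc1ccccc1 | intermediate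
12 | (2R,3S)-3,5,7-tris(benzyloxy)-2-[3,4,5-tris(benzyloxy)phenyl]chroman-4-one | O=C1c2c(OCc3ccccc3)cc(OCc3ccccc3)cc2O[C@H](c2cc(OCc3ccccc3)c(OCc3ccccc3)c(OCc3ccccc3)c2)[C@@H]1OCc1ccccc1 | intermediate
13 | (2R,3R,4R)-3,5,7-tris(benzyloxy)-2-[3,4,5-tris(benzyloxy)phenyl]chroman-4-ol | O[C@@H]1c2c(OCc3ccccc3)cc(OCc3ccccc3)cc2O[C@H](c2cc(OCc3ccccc3)c(OCc3ccccc3)c(OCc3ccccc3)c2)[C@@H]1OCc1ccccc1 | intermediate
14 | (−)-epigallocatechin | O[C@@H]1Cc2c(cc(O)cc2O)O[C@@H]1c1cc(O)c(O)c(O)c1 | starting material
15 | (2R,3R)-5,7-bis(benzyloxy)-2-[3,4,5-tris(benzyloxy)phenyl]chroman-3-ol | O[C@@H]1Cc2c(cc(OCc3ccccc3)cc2OCc2ccccc2)O[C@@H]1c1cc(OCc2ccccc2)c(OCc2ccccc2)c(OCc2ccccc2)c1 | intermediate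
16 | 3,4,5-tris(benzyloxy)benzoic acid | O=C(O)c1cc(OCc2ccccc2)c(OCc2ccccc2)c(OCc2ccccc2)c1 | starting material
17 | (2R,3R)-5,7-bis(benzyloxy)-2-[3,4,5-tris(benzyloxy)phenyl]chroman-3-yl 3,4,5-tris(benzyloxy)benzoate | O=C(O[C@@H]1Cc2c(cc(OCc3ccccc3)cc2OCc2ccccc2)O[C@@H]1c1cc(OCc2ccccc2)c(OCc2ccccc2)c(OCc2ccccc2)c1)c1cc(OCc2ccccc2)c(OCc2ccccc2)c(OCc2ccccc2)c1 | intermediate
18 | (2R,3R)-5,7-bis(benzyloxy)-8-bromo-2-[3,4,5-tris(benzyloxy)phenyl]chroman-3-yl 3,4,5-tris(benzyloxy)benzoate | O=C(O[C@@H]1Cc2c(c(Br)c(OCc3ccccc3)cc2OCc2ccccc2)O[C@@H]1c1cc(OCc2ccccc2)c(OCc2ccccc2)c(OCc2ccccc2)c1)c1cc(OCc2ccccc2)c(OCc2ccccc2)c(OCc2ccccc2)c1 | intermediate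
19 | tetradeca-O-benzyl 8-bromo-epigallocatechin-(4β→6)-epigallocatechin 3-O-gallate (bromine on C8 of the lower unit) | O=C(O[C@@H]1Cc2c(c(Br)c(OCc3ccccc3)c([C@H]3c4c(OCc5ccccc5)cc(OCc5ccccc5)cc4O[C@H](c4cc(OCc5ccccc5)c(OCc5ccccc5)c(OCc5ccccc5)c4)[C@@H]3OCc3ccccc3)c2OCc2ccccc2)O[C@@H]1c1cc(OCc2ccccc2)c(OCc2ccccc2)c(OCc2ccccc2)c1)c1cc(OCc2ccccc2)c(OCc2ccccc2)c(OCc2ccccc2)c1 | intermediate
20 | (−)-epigallocatechin-(4β→6)-(−)-epigallocatechin 3-O-gallate | O=C(O[C@@H]1Cc2c(cc(O)c([C@H]3c4c(O)cc(O)cc4O[C@H](c4cc(O)c(O)c(O)c4)[C@@H]3O)c2O)O[C@@H]1c1cc(O)c(O)c(O)c1)c1cc(O)c(O)c(O)c1 | target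

**Step count and risk**

Total step count: 12. Longest linear sequence: 8 steps (steps 1, 3, 4, 5, 6, 7, 11, 12, from 1,3,5-trifluorobenzene).

The three steps most likely to fail, most risky first:

First, step 5. The processes at risk are insufficient enantiofacial or syn/anti control in the catalysed allylboration of the hindered boronate, and base-induced migration of the exocyclic alkene into the ring during fluoride displacement. The fallback replaces catalyst control by auxiliary control and closes the ring on a substrate without an allylic ether; it sets out from 9 (and from 2 as aryllithium 5) and comes back at 13. Commercial (S)-4-benzyl-3-[(benzyloxy)acetyl]oxazolidin-2-one is enolised with Bu2BOTf and iPr2NEt and added to 9 in an Evans syn-glycolate aldol reaction, which should give the syn-aldol imide F1. AlMe3 and N,O-dimethylhydroxylamine hydrochloride convert it into the Weinreb amide F2. Aryllithium 5 (2.5 equiv, −78 °C) then gives the β-hydroxy ketone F3, and hydroxyl-directed reduction with Me4NBH(OAc)3 (Evans–Saksena) gives the 1,3-anti diol F4. KH with 18-crown-6 in THF closes ring C by the same fluoride displacement, O1 being the only oxygen that can reach C8a in a six-membered ring, and delivers 13.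

Second, step 4. The processes at risk are slow borylcupration of the hindered 1,1-disubstituted alkene and loss of enol-ether geometry in the elimination, which would turn into anti selectivity in step 5. The fallback fixes the geometry by cross-coupling and homologation; it sets out from 2 (through arylzinc 6) and comes back at 8. Benzyl formate is converted with CBr4 and PPh3 into 1-(benzyloxy)-2,2-dibromoethene F5. Negishi coupling of 6 with F5 should replace selectively the less hindered bromine trans to the benzyloxy group and give the (Z)-bromo enol ether F6. Miyaura borylation (B2pin2, PdCl2[1,1'-bis(diphenylphosphino)ferrocene], KOAc) gives the alkenyl boronate F7 with retention. Matteson homologation with LiCH2Cl (ICH2Cl, n-BuLi, −78 °C) inserts CH2 into the C–B bond with retention of alkene geometry and gives 8.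

Third, step 11. The processes at risk are self-condensation of the electrophile through its own unsubstituted C8 and C6, and slow attack by the hindered C6 of 18. The fallback protects C8 of the electrophile as well, which allows more forcing coupling conditions; it sets out from 13 and comes back at 20. NBS at −78 °C brominates C8 of 13 to give the 8-bromo 4-ol F8. Coupling of F8 with 18 (stoichiometric TMSOTf, −40 °C to −20 °C) gives the 8,8'-dibromo dimer F9. Hydrogenolysis under the conditions of step 12 removes both bromines together with the benzyl groups and gives 20.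

**Further compounds**

F1 | step 5 | (S)-4-benzyl-3-[(2S,3R)-2-(benzyloxy)-3-hydroxy-3-[3,4,5-tris(benzyloxy)phenyl]propanoyl]oxazolidin-2-one | O=C([C@@H](OCc1ccccc1)[C@H](O)c1cc(OCc2ccccc2)c(OCc2ccccc2)c(OCc2ccccc2)c1)N1C(=O)OC[C@@H]1Cc1ccccc1
F2 | step 5 | (2S,3R)-2-(benzyloxy)-3-hydroxy-N-methoxy-N-methyl-3-[3,4,5-tris(benzyloxy)phenyl]propanamide | CON(C)C(=O)[C@@H](OCc1ccccc1)[C@H](O)c1cc(OCc2ccccc2)c(OCc2ccccc2)c(OCc2ccccc2)c1
F3 | step 5 | (2S,3R)-2-(benzyloxy)-1-[2,4-bis(benzyloxy)-6-fluorophenyl]-3-hydroxy-3-[3,4,5-tris(benzyloxy)phenyl]propan-1-one | O=C(c1c(F)cc(OCc2ccccc2)cc1OCc1ccccc1)[C@@H](OCc1ccccc1)[C@H](O)c1cc(OCc2ccccc2)c(OCc2ccccc2)c(OCc2ccccc2)c1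
F4 | step 5 | (1R,2S,3R)-2-(benzyloxy)-1-[2,4-bis(benzyloxy)-6-fluorophenyl]-3-[3,4,5-tris(benzyloxy)phenyl]propane-1,3-diol | O[C@H](c1c(F)cc(OCc2ccccc2)cc1OCc1ccccc1)[C@@H](OCc1ccccc1)[C@H](O)c1cc(OCc2ccccc2)c(OCc2ccccc2)c(OCc2ccccc2)c1
F5 | step 4 | 1-(benzyloxy)-2,2-dibromoethene | BrC(Br)=COCc1ccccc1
F6 | step 4 | 1,5-bis(benzyloxy)-2-[(Z)-2-(benzyloxy)-1-bromoethenyl]-3-fluorobenzene | Br/C(=C\OCc1ccccc1)c1c(F)cc(OCc2ccccc2)cc1OCc1ccccc1
F7 | step 4 | 2-[(E)-2-(benzyloxy)-1-[2,4-bis(benzyloxy)-6-fluorophenyl]ethenyl]-4,4,5,5-tetramethyl-1,3,2-dioxaborolane | CC1(C)OB(/C(=C\OCc2ccccc2)c2c(F)cc(OCc3ccccc3)cc2OCc2ccccc2)OC1(C)C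
F8 | step 11 | (2R,3R,4R)-3,5,7-tris(benzyloxy)-8-bromo-2-[3,4,5-tris(benzyloxy)phenyl]chroman-4-ol | O[C@@H]1c2c(OCc3ccccc3)cc(OCc3ccccc3)c(Br)c2O[C@H](c2cc(OCc3ccccc3)c(OCc3ccccc3)c(OCc3ccccc3)c2)[C@@H]1OCc1ccccc1
F9 | step 11 | tetradeca-O-benzyl 8,8'-dibromo-epigallocatechin-(4β→6)-epigallocatechin 3-O-gallate (bromine on C8 of each unit) | O=C(O[C@@H]1Cc2c(c(Br)c(OCc3ccccc3)c([C@H]3c4c(OCc5ccccc5)cc(OCc5ccccc5)c(Br)c4O[C@H](c4cc(OCc5ccccc5)c(OCc5ccccc5)c(OCc5ccccc5)c4)[C@@H]3OCc3ccccc3)c2OCc2ccccc2)O[C@@H]1c1cc(OCc2ccccc2)c(OCc2ccccc2)c(OCc2ccccc2)c1)c1cc(OCc2ccccc2)c(OCc2ccccc2)c(OCc2ccccc2)c1
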